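The carbocycle of the target (C4a, C5, C6, C7, C8, C8a; isochromene numbering) carries a tertiary α-ketol, the C8 ketone beside C7(OH)CH3, with the C6 carbinol next to it. This is the product pattern of an α-ketol rearrangement, so everything rests on the C6–C7 bond: an aluminium-chelated 1-acetylcyclopent-2-en-1-ol, built from (S)-4-silyloxycyclopentenone, shifts its C6–C8 ring bond onto the acetyl carbon. One operation enlarges the five-membered ring to the cyclohexenone, creates the C8 ketone and sets the quaternary C7 carbinol cis to O6. An amine-relayed closure of the pyran onto an enynone, a late hindered esterification and acidolysis finish the route.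

Key step: step 7

Remark: the isochromene numbering of the target (C1, O2, C3, C4, C4a, C5 to C8, C8a) is used for all intermediates, TBS = tert-butyldimethylsilyl, and the three starting materials and all unnumbered reagents are assumed to be purchasable.

Step 1
Reactants: 1 (S)-4-(TBS-oxy)cyclopent-2-en-1-one
Product: 2 (S)-4-(TBS-oxy)-2-iodocyclopent-2-en-1-one
Conditions: I2, pyridine, CH2Cl2, 0 °C to rt
Reagents that add atoms: iodine, II
Why: α-Iodination of the enone through the pyridine adduct (conjugate addition, iodination of the enolate, elimination) is standard for 4-silyloxycyclopentenones and should leave the silyloxy stereocenter (the later C6) untouched.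

Step 2
Reactants: 2 (S)-4-(TBS-oxy)-2-iodocyclopent-2-en-1-one
Product: 3 (S)-4-(TBS-oxy)-2-(hydroxymethyl)cyclopent-2-en-1-one
Conditions: Bu3SnCH2OH, Pd(PPh3)4 (cat.), 1,4-dioxane, 80 °C
Reagents that add atoms: (tributylstannyl)methanol, CCCC[Sn](CCCC)(CCCC)CO
Why: Stille coupling of the α-iodoenone with the hydroxymethylstannane should bring in C1 with its oxygen under neutral conditions that neither enolise nor eliminate the γ-silyloxy enone.

Step 3
Reactants: 3 (S)-4-(TBS-oxy)-2-(hydroxymethyl)cyclopent-2-en-1-one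
Product: 4 (S)-4-(TBS-oxy)-2-(TBS-oxymethyl)cyclopent-2-en-1-one
Conditions: TBSCl, imidazole, DMF, 0 °C to rt
Reagents that add atoms: tert-butyldimethylsilyl chloride, CC(C)(C)[Si](C)(C)Cl
Why: Routine silylation of the primary allylic alcohol should mask the later ring oxygen O2 against the organometallic and oxidative steps that follow.

Step 4
Reactants: 4 (S)-4-(TBS-oxy)-2-(TBS-oxymethyl)cyclopent-2-en-1-one
Product: 5 (1S,4S)-4-(TBS-oxy)-2-(TBS-oxymethyl)-1-ethynylcyclopent-2-en-1-ol (major C1 epimer drawn; the minor epimer is carried along)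
Conditions: HC≡CMgBr, THF, −78 to −20 °C; aq. NH4Cl
Reagents that add atoms: ethynylmagnesium bromide, C#C[Mg]Br
Why: 1,2-Addition of the acetylide Grignard reagent to the enone carbonyl at low temperature should outrun enolisation, and the configuration of the new carbinol is irrelevant because step 5 erases it.

Step 5
Reactants: 5 (1S,4S)-4-(TBS-oxy)-2-(TBS-oxymethyl)-1-ethynylcyclopent-2-en-1-ol
Product: 6 (S)-5-(TBS-oxy)-2-(TBS-oxymethyl)-3-ethynylcyclopent-2-en-1-one
Conditions: C5H5NH[CrO3Cl] (pyridinium chlorochromate), 4 Å molecular sieves, CH2Cl2, rt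
Reagents that add atoms: pyridinium chlorochromate, [O-][Cr](=O)(=O)Cl.c1cc[nH+]cc1
Why: Babler–Dauben oxidative 1,3-transposition (allylic chromate [3,3] shift, then oxidation) should place the carbonyl (C8) next to the silyloxy carbon (C6) and leave the ethynyl group on the β-carbon (C4a) without touching the stereocenter.

Step 6
Reactants: 6 (S)-5-(TBS-oxy)-2-(TBS-oxymethyl)-3-ethynylcyclopent-2-en-1-one
Product: 8 1-[(1R,5S)-5-(TBS-oxy)-2-(TBS-oxymethyl)-3-ethynyl-1-hydroxycyclopent-2-en-1-yl]ethan-1-one (tertiary hydroxyl cis to the silyloxy group), via 1-ethoxyvinyl carbinol 7 (not isolated)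
Conditions: CH2=C(OEt)Li (2.5 equiv, from ethyl vinyl ether and t-BuLi, THF, −78 to 0 °C), THF, −78 °C; aq. NH4Cl; then 5% aq. oxalic acid, THF, 0 °C
Reagents that add atoms: 1-ethoxyvinyllithium, [Li]C(=C)OCC; water, O
Why: 1,2-Addition of the acyl anion equivalent should occur on the carbonyl face anti to the adjacent C6 silyloxy group (substrate control), so the C8 hydroxyl ends cis to O6, and mild enol ether hydrolysis should then unveil the methyl ketone.

Step 7
Reactants: 8 1-[(1R,5S)-5-(TBS-oxy)-2-(TBS-oxymethyl)-3-ethynyl-1-hydroxycyclopent-2-en-1-yl]ethan-1-one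
Product: 9 (5S,6S)-5-(TBS-oxy)-2-(TBS-oxymethyl)-3-ethynyl-6-hydroxy-6-methylcyclohex-2-en-1-one
Conditions: Me2AlCl (1.2 equiv), CH2Cl2, −78 °C to rt; aqueous work-up
Reagents that add atoms: none
Why: Me2AlCl should turn the tertiary hydroxyl into an aluminium alkoxide that chelates the acetyl oxygen, and in this syn-periplanar five-membered chelate the C6–C8 ring bond lies over the carbonyl π* and shifts suprafacially from C8 to the acetyl carbon C7 while C8–O becomes the ketone; this is an α-ketol (acyloin) rearrangement, the reaction type of the D-homoannulation of 17-hydroxy-20-ketosteroids. No ring is closed: the five-membered carbocycle is enlarged to the six-membered one by this 1,2-shift, with retention at the migrating C6. The new C7 stereocenter is fixed by the chelate geometry, because with the acetyl oxygen held syn to the C8 oxygen the new hydroxyl appears on the face of the old C8 hydroxyl, that is cis to O6 (set in step 6), and the methyl group trans. Two selectivities are needed: the chelated cisoid rotamer over the transoid one, which the bidentate aluminium alkoxide in a non-coordinating solvent should secure, and C6 over C8a migration, which is not critical because a first shift of C8a followed by the methyl shift that restores conjugation would lead to the same constitution and configuration. The conjugated C8 enone, extended by the alkyne, and the relief of cyclopentene strain should make the shift irreversible.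

Step 8
Reactants: 10 (E)-3-iodoacrylic acid
Product: 11 tert-butyl (E)-3-iodoacrylate
Conditions: tert-butyl 2,2,2-trichloroacetimidate, BF3·OEt2 (cat.), CH2Cl2/cyclohexane, rt
Reagents that add atoms: tert-butyl 2,2,2-trichloroacetimidate, CC(C)(C)OC(=N)C(Cl)(Cl)Cl
Why: Acid-catalysed tert-butylation of the carboxylic acid by the imidate should proceed without touching the (E)-vinyl iodide.

Step 9
Reactants: 9 (5S,6S)-5-(TBS-oxy)-2-(TBS-oxymethyl)-3-ethynyl-6-hydroxy-6-methylcyclohex-2-en-1-one; 11 tert-butyl (E)-3-iodoacrylate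
Product: 12 tert-butyl (E)-5-[(4S,5S)-5-(TBS-oxy)-2-(TBS-oxymethyl)-4-hydroxy-4-methyl-3-oxocyclohex-1-en-1-yl]pent-2-en-4-ynoate
Conditions: Pd(PPh3)2Cl2 (cat.), CuI (cat.), iPr2NEt, THF, rt
Reagents that add atoms: none
Why: Sonogashira coupling of the terminal alkyne with the vinyl iodide should retain the E geometry, and the tertiary amine base avoids conjugate addition to the ynenone.

Step 10
Reactants: 12 tert-butyl (E)-5-[(4S,5S)-5-(TBS-oxy)-2-(TBS-oxymethyl)-4-hydroxy-4-methyl-3-oxocyclohex-1-en-1-yl]pent-2-en-4-ynoate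
Product: 14 tert-butyl (E)-3-[(6S,7S)-6,7-dihydroxy-7-methyl-8-oxo-5,6,7,8-tetrahydro-1H-isochromen-3-yl]acrylate, via C3 diethylamino dienone 13 (not isolated)
Conditions: Et2NH, EtOH, rt; evaporation; then 48% aq. HF, MeCN, 0 °C to rt
Reagents that add atoms: diethylamine, CCNCC (its atoms are carried in 13 only and leave again before 14)
Why: Diethylamine should add in 1,6-fashion (aza-Michael addition to an enynone) to the alkyne carbon C3, which is conjugated with the C8 ketone and remote from the hindered ring, and aqueous HF should then remove both silyl groups and let the freed C1 hydroxyl replace the amine at C3 by enaminone hydrolysis and cyclodehydration, which fixes the six-membered 2H-pyran regiochemistry.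

Step 11
Reactants: 15 5-methylbenzene-1,2,3-triol
Product: 16 2,2,6-trimethyl-1,3-benzodioxol-4-ol
Conditions: 2,2-dimethoxypropane, TsOH (cat.), toluene, reflux with removal of MeOH
Reagents that add atoms: 2,2-dimethoxypropane, COC(C)(C)OC
Why: Acid-catalysed transketalisation can bridge only two adjacent hydroxyls, and the symmetry of the triol should make the mono-acetonide a single compound.

Step 12
Reactants: 16 2,2,6-trimethyl-1,3-benzodioxol-4-ol
Product: 17 4-hydroxy-2,2,6-trimethyl-1,3-benzodioxole-5-carbaldehyde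
Conditions: MgCl2, Et3N, paraformaldehyde, MeCN, reflux; dilute aq. HCl
Reagents that add atoms: paraformaldehyde (as formaldehyde), C=O
Why: Magnesium-mediated ortho-formylation of phenols is ortho-specific, and the only free ortho position lies between the hydroxyl and the methyl group, which is the carbon that must carry the carboxyl.

Step 13
Reactants: 17 4-hydroxy-2,2,6-trimethyl-1,3-benzodioxole-5-carbaldehyde
Product: 18 4-methoxy-2,2,6-trimethyl-1,3-benzodioxole-5-carbaldehyde
Conditions: MeI, K2CO3, DMF, rt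
Reagents that add atoms: iodomethane, CI
Why: Williamson methylation of the single free phenol should install the methoxy group ortho to the carbonyl.

Step 14
Reactants: 18 4-methoxy-2,2,6-trimethyl-1,3-benzodioxole-5-carbaldehyde
Product: 19 4-methoxy-2,2,6-trimethyl-1,3-benzodioxole-5-carboxylic acid
Conditions: NaClO2, NaH2PO4, 2-methyl-2-butene, t-BuOH/H2O, rt
Reagents that add atoms: sodium chlorite, [Na+].[O-]Cl=O
Why: Pinnick oxidation should convert the electron-rich aryl aldehyde to the acid without harming the ketal, the alkene trapping the hypochlorous acid.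

Step 15
Reactants: 19 4-methoxy-2,2,6-trimethyl-1,3-benzodioxole-5-carboxylic acid; 14 tert-butyl (E)-3-[(6S,7S)-6,7-dihydroxy-7-methyl-8-oxo-5,6,7,8-tetrahydro-1H-isochromen-3-yl]acrylate
Product: 21 (6S,7S)-3-[(E)-3-tert-butoxy-3-oxoprop-1-en-1-yl]-7-hydroxy-7-methyl-8-oxo-5,6,7,8-tetrahydro-1H-isochromen-6-yl 4-methoxy-2,2,6-trimethyl-1,3-benzodioxole-5-carboxylate, via aroyl chloride 20 (not isolated)
Conditions: 19, 1-chloro-N,N,2-trimethylprop-1-en-1-amine, CH2Cl2, 0 °C to rt; then 14, Et3N, DMAP (cat.), CH2Cl2, rt to 40 °C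
Reagents that add atoms: 1-chloro-N,N,2-trimethylprop-1-en-1-amine, CC(C)=C(Cl)N(C)C (its chlorine is carried in 20 only)
Why: DMAP-catalysed acylation by the electron-rich, doubly ortho-substituted aroyl chloride should take the secondary C6 hydroxyl in preference to the tertiary C7 hydroxyl on steric grounds, and no stereocenter is touched.

Step 16
Reactants: 21 (6S,7S)-3-[(E)-3-tert-butoxy-3-oxoprop-1-en-1-yl]-7-hydroxy-7-methyl-8-oxo-5,6,7,8-tetrahydro-1H-isochromen-6-yl 4-methoxy-2,2,6-trimethyl-1,3-benzodioxole-5-carboxylate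
Product: 22 (E)-3-[(6S,7S)-6-[(3,4-dihydroxy-2-methoxy-6-methylbenzoyl)oxy]-7-hydroxy-7-methyl-8-oxo-5,6,7,8-tetrahydro-1H-isochromen-3-yl]acrylic acid (CNP0446308.3)
Conditions: TFA/CH2Cl2/H2O, anisole, 0 °C to rt
Reagents that add atoms: none
Why: Acidolysis should cleave the tert-butyl ester and hydrolyse the catechol acetonide in one operation, anisole trapping the tert-butyl cation, while the vinylogous-ester pyran, the α-ketol and the hindered benzoate should tolerate the brief acid exposure.

Compound list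
1 | (S)-4-[(tert-butyldimethylsilyl)oxy]cyclopent-2-en-1-one | CC(C)(C)[Si](C)(C)O[C@H]1CC(=O)C=C1 | starting material
2 | (S)-4-[(tert-butyldimethylsilyl)oxy]-2-iodocyclopent-2-en-1-one | CC(C)(C)[Si](C)(C)O[C@H]1CC(=O)C(I)=C1 | intermediate
3 | (S)-4-[(tert-butyldimethylsilyl)oxy]-2-(hydroxymethyl)cyclopent-2-en-1-one | CC(C)(C)[Si](C)(C)O[C@H]1CC(=O)C(CO)=C1 | intermediate
4 | (S)-4-[(tert-butyldimethylsilyl)oxy]-2-{[(tert-butyldimethylsilyl)oxy]methyl}cyclopent-2-en-1-one | CC(C)(C)[Si](C)(C)O[C@H]1CC(=O)C(CO[Si](C)(C)C(C)(C)C)=C1 | intermediate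
5 | (1S,4S)-4-[(tert-butyldimethylsilyl)oxy]-2-{[(tert-butyldimethylsilyl)oxy]methyl}-1-ethynylcyclopent-2-en-1-ol (major C1 epimer, hydroxyl cis to the C4 silyloxy group) | CC(C)(C)[Si](C)(C)O[C@H]1C[C@](O)(C#C)C(CO[Si](C)(C)C(C)(C)C)=C1 | intermediate
6 | (S)-5-[(tert-butyldimethylsilyl)oxy]-2-{[(tert-butyldimethylsilyl)oxy]methyl}-3-ethynylcyclopent-2-en-1-one | CC(C)(C)[Si](C)(C)O[C@H]1CC(C#C)=C(CO[Si](C)(C)C(C)(C)C)C1=O | intermediate
7 | (1R,5S)-5-[(tert-butyldimethylsilyl)oxy]-2-{[(tert-butyldimethylsilyl)oxy]methyl}-1-(1-ethoxyvinyl)-3-ethynylcyclopent-2-en-1-ol | CC(C)(C)[Si](C)(C)O[C@H]1CC(C#C)=C(CO[Si](C)(C)C(C)(C)C)[C@]1(O)C(=C)OCC | intermediate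
8 | 1-[(1R,5S)-5-[(tert-butyldimethylsilyl)oxy]-2-{[(tert-butyldimethylsilyl)oxy]methyl}-3-ethynyl-1-hydroxycyclopent-2-en-1-yl]ethan-1-one | CC(C)(C)[Si](C)(C)O[C@H]1CC(C#C)=C(CO[Si](C)(C)C(C)(C)C)[C@]1(O)C(C)=O | intermediate
9 | (5S,6S)-5-[(tert-butyldimethylsilyl)oxy]-2-{[(tert-butyldimethylsilyl)oxy]methyl}-3-ethynyl-6-hydroxy-6-methylcyclohex-2-en-1-one | CC(C)(C)[Si](C)(C)O[C@H]1CC(C#C)=C(CO[Si](C)(C)C(C)(C)C)C(=O)[C@@]1(C)O | intermediate
10 | (E)-3-iodoacrylic acid | OC(=O)/C=C/I | starting material
11 | tert-butyl (E)-3-iodoacrylate | CC(C)(C)OC(=O)/C=C/I | intermediate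
12 | tert-butyl (E)-5-[(4S,5S)-5-[(tert-butyldimethylsilyl)oxy]-2-{[(tert-butyldimethylsilyl)oxy]methyl}-4-hydroxy-4-methyl-3-oxocyclohex-1-en-1-yl]pent-2-en-4-ynoate | CC(C)(C)[Si](C)(C)O[C@H]1CC(C#C/C=C/C(=O)OC(C)(C)C)=C(CO[Si](C)(C)C(C)(C)C)C(=O)[C@@]1(C)O | intermediate
13 | tert-butyl (2E)-5-[(4S,5S)-5-[(tert-butyldimethylsilyl)oxy]-2-{[(tert-butyldimethylsilyl)oxy]methyl}-4-hydroxy-4-methyl-3-oxocyclohex-1-en-1-yl]-4-(diethylamino)penta-2,4-dienoate (geometry of the push–pull C4=C5 bond not fixed) | CC(C)(C)[Si](C)(C)O[C@H]1CC(C=C(/C=C/C(=O)OC(C)(C)C)N(CC)CC)=C(CO[Si](C)(C)C(C)(C)C)C(=O)[C@@]1(C)O | intermediate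
14 | tert-butyl (E)-3-[(6S,7S)-6,7-dihydroxy-7-methyl-8-oxo-5,6,7,8-tetrahydro-1H-isochromen-3-yl]acrylate | O[C@H]1CC2=C(COC(/C=C/C(=O)OC(C)(C)C)=C2)C(=O)[C@@]1(C)O | intermediate
15 | 5-methylbenzene-1,2,3-triol | Cc1cc(O)c(O)c(O)c1 | starting material
16 | 2,2,6-trimethyl-1,3-benzodioxol-4-ol | Cc1cc(O)c2OC(C)(C)Oc2c1 | intermediate
17 | 4-hydroxy-2,2,6-trimethyl-1,3-benzodioxole-5-carbaldehyde | Cc1cc2OC(C)(C)Oc2c(O)c1C=O | intermediate
18 | 4-methoxy-2,2,6-trimethyl-1,3-benzodioxole-5-carbaldehyde | COc1c(C=O)c(C)cc2OC(C)(C)Oc12 | intermediate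
19 | 4-methoxy-2,2,6-trimethyl-1,3-benzodioxole-5-carboxylic acid | COc1c(C(=O)O)c(C)cc2OC(C)(C)Oc12 | intermediate
20 | 4-methoxy-2,2,6-trimethyl-1,3-benzodioxole-5-carbonyl chloride | COc1c(C(Cl)=O)c(C)cc2OC(C)(C)Oc12 | intermediate
21 | (6S,7S)-3-[(E)-3-tert-butoxy-3-oxoprop-1-en-1-yl]-7-hydroxy-7-methyl-8-oxo-5,6,7,8-tetrahydro-1H-isochromen-6-yl 4-methoxy-2,2,6-trimethyl-1,3-benzodioxole-5-carboxylate | COc1c(C(=O)O[C@H]3CC4=C(COC(/C=C/C(=O)OC(C)(C)C)=C4)C(=O)[C@@]3(C)O)c(C)cc2OC(C)(C)Oc12 | intermediate
22 | (E)-3-[(6S,7S)-6-[(3,4-dihydroxy-2-methoxy-6-methylbenzoyl)oxy]-7-hydroxy-7-methyl-8-oxo-5,6,7,8-tetrahydro-1H-isochromen-3-yl]acrylic acid | COc1c(O)c(O)cc(C)c1C(=O)O[C@H]1CC2=C(COC(/C=C/C(=O)O)=C2)C(=O)[C@@]1(C)O | target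

Total step count: 16.
Longest linear sequence: 11 steps (steps 1 to 7, 9, 10, 15 and 16, from 1 to 22).

Steps most likely to fail

Step 7 (key step). The shift may run through the non-chelated transoid rotamer, which would put the C7 hydroxyl trans to O6, or the Lewis acid may ionise the allylic C8 oxygen or loosen a silyl ether before the shift takes place. The fallback uses the complementary stereochemical mode of the same rearrangement type. It sets out from enone 6. Wittig olefination with Ph3P=CHCH3 should give the exocyclic ethylidene diene F1. OsO4/NMO dihydroxylation of this least hindered alkene, on the face anti to the silyloxy group, should give the diol F2 with the tertiary hydroxyl trans to O6. Dess–Martin oxidation of the secondary alcohol should give the C8-epimeric ketol F3. NaH in THF should then trigger the base-mediated α-ketol rearrangement through the transoid alkoxide, in which the new hydroxyl appears on the face of the former acetyl group, that is cis to O6. The route is rejoined at 9.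

Step 10. The amine may add at C4 under the influence of the acrylate instead of at C3, the exchange of the amine for the C1 hydroxyl may stop at the open keto form, or the new pyran may be hydrated by the aqueous acid. The fallback closes the ring by π-acid catalysis instead of the polar relay. It sets out from 12. HF·pyridine in THF should give the triol enynone F4, and a gold-catalysed 6-endo-dig hydroalkoxylation (Ph3PAuNTf2 cat., CH2Cl2, rt) of the C1 hydroxyl onto C3 should give the pyran. The route is rejoined at 14.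

Step 15. Acylation by the doubly ortho-substituted aroyl chloride may be too slow, so that base-induced elimination across C5–C6 or acylation of the tertiary O7 competes. The fallback activates the alcohol instead of relying on acyl transfer catalysis. It sets out from 14. Bu2SnO (toluene, reflux, removal of water) should give the stannylene acetal F5, whose secondary oxygen should be acylated by aroyl chloride 20 without amine base. The route is rejoined at 21.

Further compounds
F1 | step 7 | tert-butyl{[(1S,2Z)-2-ethylidene-4-ethynyl-3-{[(tert-butyldimethylsilyl)oxy]methyl}cyclopent-3-en-1-yl]oxy}dimethylsilane (expected major alkene isomer; either isomer converges) | CC(C)(C)[Si](C)(C)O[C@H]1CC(C#C)=C(CO[Si](C)(C)C(C)(C)C)/C1=C/C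
F2 | step 7 | (5S)-5-[(tert-butyldimethylsilyl)oxy]-2-{[(tert-butyldimethylsilyl)oxy]methyl}-3-ethynyl-1-(1-hydroxyethyl)cyclopent-2-en-1-ol with the tertiary hydroxyl trans to the C5 silyloxy group | CC(C)(C)[Si](C)(C)O[C@H]1CC(C#C)=C(CO[Si](C)(C)C(C)(C)C)[C@@]1(O)[C@@H](C)O
F3 | step 7 | 1-[(1S,5S)-5-[(tert-butyldimethylsilyl)oxy]-2-{[(tert-butyldimethylsilyl)oxy]methyl}-3-ethynyl-1-hydroxycyclopent-2-en-1-yl]ethan-1-one (C1 epimer of 8) | CC(C)(C)[Si](C)(C)O[C@H]1CC(C#C)=C(CO[Si](C)(C)C(C)(C)C)[C@@]1(O)C(C)=O
F4 | step 10 | tert-butyl (E)-5-[(4S,5S)-4,5-dihydroxy-2-(hydroxymethyl)-4-methyl-3-oxocyclohex-1-en-1-yl]pent-2-en-4-ynoate | O[C@H]1CC(C#C/C=C/C(=O)OC(C)(C)C)=C(CO)C(=O)[C@@]1(C)O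
F5 | step 15 | 2,2-dibutyl-1,3,2-dioxastannolane (stannylene acetal) of diol 14, tin bridging O6 and O7 | CCCC[Sn]1(CCCC)O[C@H]2CC3=C(COC(/C=C/C(=O)OC(C)(C)C)=C3)C(=O)[C@@]2(C)O1
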